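## Analysis of the target

Target 24 is a three-ring array. A central benzene ring carries four methoxy groups (positions 2, 3, 5, 6) and, para to each other at positions 1 and 4, two different indol-3-yl groups: a 5-hydroxyindole and a 6-(3-methylbut-2-enyl)indole. There is no stereocentre. Each aryl–indole axis is flanked by two methoxy groups on one side and by C2–H and C3a on the other, so the axes are crowded but carry no configurational information. The sensitive sites are the free 5-hydroxyindole (a para-aminophenol in disguise, easily oxidised), the acid- and electrophile-sensitive prenyl alkene, the two N–H indoles, and the tetramethoxybenzene core, which is prone to oxidative demethylation to a quinone. The synthesis is hard for three reasons: the two hindered C3–aryl bonds sit on a hexasubstituted benzene, the molecule is unsymmetrical, and one phenol must be told apart from four methyl ethers. The strategy rests on one feature: in both indoles C2 is an unsubstituted CH between N1 and the aryl-bearing C3. If C2 is taken out, C3 becomes the carbonyl carbon of a diaryl ketone and N1 the nitrogen of an ortho sulfonamide on the ring that supplies C3a and C7a. Both pyrrole rings can then be closed by inserting one carbon between a ketone carbon and a nitrogen.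

## Retrosynthetic reasoning

**From 24 to 22 (unmasking).** The last operations only remove heteroatom groups. The O–Si bond of 23 is cut to give 24, and before that the two N–S bonds of 22 are cut to give 23. The phenol is released last because a free 5-hydroxyindole is the most oxidisable function of the molecule. The sulfonyl groups are the handle the ring construction needs, so their removal is the price of the key step. Both cleavages have to leave the prenyl alkene and the four methyl ethers alone.

**From 22 to 16 and 17 (key disconnection).** In both indoles the C2=C3 and N1–C2 bonds are cut. C2 is removed as a single carbon supplied by 17, C3 becomes a diaryl ketone carbon and N1 an ortho sulfonamide nitrogen, which gives diketone 16. The cut is not made at the C3–aryl bonds, because those lie between two methoxy groups and would need two different, hindered indolyl–aryl couplings. As ketone–aryl bonds they can be made by carbonyl addition. The gain is that both heterocycles arise in one operation from a precursor that contains no indole. In the forward sense the anion 18 of 17 must add to each crowded ketone, and the carbene that follows (through 19 and 20) must be captured by the sulfonamide nitrogen to give 21 and, after protonation, 22.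

**From 16 to 15 (oxidation level).** Ketone 16 is traced to diol 15, the oxidation level at which the aryl–carbon bonds can be made from aldehydes. The oxidation must not touch the sulfonamides, the electron-rich silyloxy ring or the alkene. It must also be non-acidic, because ortho-sulfonamido diaryl carbinols ionise easily.

**From 15 to 13 and 9, and from 13 to 11 and 4 (the two aryl–carbinol bonds).** Both bonds between the central ring and the carbinol carbons are cut in turn. This leads to dibromide 11, lithiated once to 12 and, after the first addition, again to 14, and to the two aldehydes 4 and 9. Aldehydes are preferred to acid derivatives because an intermediate ketone would not survive the second metalation, whereas the alkoxide of 13 does. Two separate bromine–lithium exchanges on 11 answer the lack of symmetry, since each delivers one arm. The sulfonamide N–H of 4, 9 and 13 is carried as its anion, which costs no step and leaves the nitrogen ready for the key step.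

**From 11 to 10.** The two C–Br bonds are cut to return to 10, whose two open positions are equivalent and strongly activated. Bromine is wanted instead of two directed deprotonations because, once the first arm is attached, a sulfonamide that directs metalation onto its own ring is present. Exchange at bromine at low temperature is indifferent to it.

**From 4 to 1, and from 9 to 5 and 6 (the two arms).** In each aldehyde the N–S bond is cut (to aminoaldehydes 3 and 8) and the amine is traced to a nitro group (2 and 7), the form in which an ortho-aminobenzaldehyde is stable. For the first arm the O–Si bond of 2 is cut to give 1, and the silyl ether is placed first so that no free phenol is carried. For the second arm the aryl–CH2 bond of the prenyl group in 7 is cut to give 5 and 6. A tin reagent is the prenyl donor because an allylboron reagent would add to the formyl group. The coupling is placed first so that palladium never meets the sulfonamide or the aminoaldehyde.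

## Alternatives that were turned down

**Alternative 1: benzo ring of the hydroxyindole by furan Diels–Alder.**
- Disconnection: C3a–C7a and C4–C5 of the 5-hydroxyindole. C5, C6, C7, C7a and the phenol oxygen come from an N-Boc-2-aminofuran, and C3a and C4 from a terminal alkyne tethered through N1–C2–C3, as in the propargylic carbinol A2.
- Forward key step: heating A2 to about 180 °C (microwave, o-dichlorobenzene) triggers the intramolecular cycloaddition. The oxygen bridge opens under the push of nitrogen and the tertiary carbinol dehydrates, giving A1.
- For it: the C5 oxygen is built in, so its position cannot be wrong; no phenol protecting group is needed before the phenol appears; no transition metal is used.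
- Against it: it makes only one of the two indoles, so the prenylindole must be built separately and carried, N-silylated, through 180 °C. A2 needs an α-amino ketone on the hindered aryl group and an ethynyl addition to a ketone flanked by two methoxy groups. 2-Aminofuran carbamates are labile, and the Boc group is close to its thermolysis temperature.
- Comparison: it is stronger on placing the hydroxyl group and avoids every para-aminophenol-type intermediate. The chosen route offers in its place one ring-forming reaction for both indoles in one flask, and a precursor assembled from two simple aldehydes in a much shorter sequence.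

**Alternative 2: Larock annulation on a silylalkyne.**
- Disconnection: C3–C3a and N1–C2 of the prenylindole, leading to 2-bromo-5-prenylaniline A4 and the aryl(trimethylsilyl)alkyne A5, which already carries the other indole.
- Forward key step: Pd[P(t-Bu)3]2 (a zerovalent palladium complex) and base. Oxidative addition into A4, carbopalladation of the alkyne with silicon ending at C2, and C–N reductive elimination give A3, which still needs two C2 protodesilylations and the O-desilylation.
- For it: a convergent heteroannulation with well-understood regiocontrol by the silyl group. It delivers N–H indoles directly, with no N-protecting group to remove.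
- Against it: the new C3–C3a bond is formed at the alkyne carbon bearing the 2,6-dimethoxyaryl group, so an arylpalladium species must insert into an alkyne crowded at both ends. The two indoles need two separate annulations with two different haloanilines, the alkynes must be put on an electron-rich hindered dihalide, and two C–Si bonds must be cleaved afterwards.
- Comparison: it is at least as strong on protecting-group economy at nitrogen and on breadth of precedent. The chosen route offers that the bond to the crowded carbon already exists in the ketone (made by an unhindered aldehyde addition), that the atom delivered to the crowded centre is a single small carbon, and that both rings form together.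

**Alternative 3: nitrogen stitched in by double tandem amination.**
- Disconnection: N1–C2 and N1–C7a of both indoles. Nitrogen comes from tert-butyl carbamate A7 and carbon from the bis(bromovinyl) tetrabromide A8.
- Forward key step: Pd2(dba)3 (zerovalent palladium) with Xantphos and Cs2CO3 couples each molecule of A7 first with a vinyl bromide and then with the neighbouring aryl bromide, giving A6. Boc removal and conversion of the C6 chloride into the prenyl group follow.
- For it: no acidic N–H is carried through organolithium steps, Boc is easier to remove than a sulfonyl group, and both rings also form in one operation.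
- Against it: A8 has to be made from the same diaryl ketones by bromomethylenation, an extra step per ring that gives alkene isomers of which only the one with bromine cis to the bromoaryl ring can cyclise. Four palladium-mediated C–N couplings must succeed at hindered positions. The prenyl group is postponed to a late coupling of an unactivated aryl chloride, with its linear/branched question.
- Comparison: it is stronger on the lability of the nitrogen protecting group and on avoiding sulfonamide anions during assembly. The chosen route offers direct use of the ketones without an alkene-geometry issue, a metal-free ring closure, and the prenyl group already in place before the key step.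

Key step: step 11

Remark on the chemistry: 13 is racemic and 15 a mixture of diastereomers; both carbinol centres are erased in step 10.
Remark on the chemistry: sodium or lithium salts formed by simple N–H or O–H deprotonation of a numbered compound are treated as forms of that compound; carbon-metalated and covalently new species formed in the flask carry their own numbers.
Remark on the chemistry: the two ketone sites of 16 react independently in step 11, so 19, 20 and 21 are drawn with both sites at the same stage.

## Route

Step 1
Reactants: 1 5-hydroxy-2-nitrobenzaldehyde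
Product: 2 2-nitro-5-[(triisopropylsilyl)oxy]benzaldehyde
Conditions: i-Pr3SiCl, imidazole, DMF, rt
Reagents that add atoms: chlorotriisopropylsilane, CC(C)[Si](Cl)(C(C)C)C(C)C
Why: Silylation of an acidic phenol; the bulky silyl ether should survive the later organolithium steps and marks this oxygen as different from the four methyl ethers.

Step 2
Reactants: 2 2-nitro-5-[(triisopropylsilyl)oxy]benzaldehyde
Product: 3 2-amino-5-[(triisopropylsilyl)oxy]benzaldehyde
Conditions: Fe powder, AcOH, EtOH, 70 °C
Reagents that add atoms: none
Why: Béchamp-type reduction of the nitro group leaves the aldehyde untouched; the weakly acidic medium is chosen because a silyl ether para to a nitro group is base-labile, and the aminoaldehyde is used at once to avoid self-condensation.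

Step 3
Reactants: 3 2-amino-5-[(triisopropylsilyl)oxy]benzaldehyde
Product: 4 N-{2-formyl-4-[(triisopropylsilyl)oxy]phenyl}-4-methylbenzenesulfonamide
Conditions: TsCl, pyridine, CH2Cl2, 0 °C → rt
Reagents that add atoms: 4-methylbenzenesulfonyl chloride, Cc1ccc(cc1)S(Cl)(=O)=O
Why: N-Sulfonylation of the aniline; the ortho formyl group limits the reaction to one sulfonyl group, and the sulfonamide stops the self-condensation of the aminoaldehyde.

Step 4
Reactants: 5 4-bromo-2-nitrobenzaldehyde; 6 tributyl(3-methylbut-2-en-1-yl)stannane
Product: 7 4-(3-methylbut-2-en-1-yl)-2-nitrobenzaldehyde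
Conditions: Pd(PPh3)4 (5 mol %), DMF, 90 °C
Reagents that add atoms: none
Why: Stille allyl–aryl coupling on an electron-poor aryl bromide that adds readily to zerovalent palladium; unlike an allylboronate the stannane does not allylate the aldehyde without a Lewis acid, and C–C bond formation at the primary allyl terminus is expected because the tertiary terminus is hindered.

Step 5
Reactants: 7 4-(3-methylbut-2-en-1-yl)-2-nitrobenzaldehyde
Product: 8 2-amino-4-(3-methylbut-2-en-1-yl)benzaldehyde
Conditions: Fe powder, AcOH, EtOH, 70 °C
Reagents that add atoms: none
Why: Béchamp-type nitro reduction by electron transfer, which spares the aldehyde and the trisubstituted alkene, where hydrogenation would not.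

Step 6
Reactants: 8 2-amino-4-(3-methylbut-2-en-1-yl)benzaldehyde
Product: 9 N-[2-formyl-5-(3-methylbut-2-en-1-yl)phenyl]-4-methylbenzenesulfonamide
Conditions: TsCl, pyridine, CH2Cl2, 0 °C → rt
Reagents that add atoms: 4-methylbenzenesulfonyl chloride, Cc1ccc(cc1)S(Cl)(=O)=O
Why: N-Sulfonylation as in step 3; the alkene is inert to the sulfonyl chloride and pyridine.

Step 7
Reactants: 10 1,2,4,5-tetramethoxybenzene
Product: 11 1,4-dibromo-2,3,5,6-tetramethoxybenzene
Conditions: Br2 (2.1 equiv), CH2Cl2, 0 °C → rt
Reagents that add atoms: bromine, BrBr
Why: Electrophilic aromatic bromination; only two positions are open, they are equivalent and each is activated by two ortho methoxy groups, so no regiochemical question arises.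

Step 8
Reactants: 11 1,4-dibromo-2,3,5,6-tetramethoxybenzene; 4 N-{2-formyl-4-[(triisopropylsilyl)oxy]phenyl}-4-methylbenzenesulfonamide
Product: 13 N-{2-[(4-bromo-2,3,5,6-tetramethoxyphenyl)(hydroxy)methyl]-4-[(triisopropylsilyl)oxy]phenyl}-4-methylbenzenesulfonamide (racemic), via (4-bromo-2,3,5,6-tetramethoxyphenyl)lithium 12 (not isolated)
Conditions: n-BuLi (1.0 equiv), THF, −78 °C; then 4 (pre-treated with NaH, THF, 0 °C), −78 → 0 °C; sat. aq NH4Cl
Reagents that add atoms: none
Why: Bromine–lithium exchange stops after one bromine because the aryl anion resists a second exchange at −78 °C, and the aryllithium adds 1,2 to the aldehyde, whose sulfonamide is already a sodium salt and so cannot quench it; the new carbinol centre is formed without control and is erased in step 10, and the work-up is kept neutral because the carbinol ionises readily under acid.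

Step 9
Reactants: 13 N-{2-[(4-bromo-2,3,5,6-tetramethoxyphenyl)(hydroxy)methyl]-4-[(triisopropylsilyl)oxy]phenyl}-4-methylbenzenesulfonamide; 9 N-[2-formyl-5-(3-methylbut-2-en-1-yl)phenyl]-4-methylbenzenesulfonamide
Product: 15 1-{hydroxy[2-(tosylamino)-5-(triisopropylsilyloxy)phenyl]methyl}-4-{hydroxy[2-(tosylamino)-4-(3-methylbut-2-en-1-yl)phenyl]methyl}-2,3,5,6-tetramethoxybenzene (mixture of diastereomers), via disodium-salt aryllithium 14 (not isolated)
Conditions: NaH (2.2 equiv), THF, 0 °C; t-BuLi (2.1 equiv), −78 °C; then 9 (1.5 equiv, pre-treated with NaH, THF, 0 °C), −78 → 0 °C; sat. aq NH4Cl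
Reagents that add atoms: none
Why: With O–H and N–H removed first, bromine–lithium exchange by t-BuLi (the second equivalent destroys the tert-butyl bromide) is much faster than any deprotonation of the tosyl or prenyl groups, and the aryllithium adds to the aldehyde of the pre-formed sodium salt of 9; the second carbinol centre is uncontrolled and is erased in step 10.

Step 10
Reactants: 15 1-{hydroxy[2-(tosylamino)-5-(triisopropylsilyloxy)phenyl]methyl}-4-{hydroxy[2-(tosylamino)-4-(3-methylbut-2-en-1-yl)phenyl]methyl}-2,3,5,6-tetramethoxybenzene
Product: 16 1-[2-(tosylamino)-5-(triisopropylsilyloxy)benzoyl]-4-[2-(tosylamino)-4-(3-methylbut-2-en-1-yl)benzoyl]-2,3,5,6-tetramethoxybenzene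
Conditions: Dess–Martin periodinane (2.6 equiv), NaHCO3, CH2Cl2, 0 °C → rt
Reagents that add atoms: none
Why: Dess–Martin oxidation handles hindered secondary benzylic alcohols quickly under buffered, non-acidic conditions, so the ionisation-prone carbinols, the sulfonamides, the silyl ether and the alkene should be left intact.

Step 11
Reactants: 16 1-[2-(tosylamino)-5-(triisopropylsilyloxy)benzoyl]-4-[2-(tosylamino)-4-(3-methylbut-2-en-1-yl)benzoyl]-2,3,5,6-tetramethoxybenzene; 17 (trimethylsilyl)diazomethane
Product: 22 3-{4-[6-(3-methylbut-2-en-1-yl)-1-tosylindol-3-yl]-2,3,5,6-tetramethoxyphenyl}-1-tosyl-5-[(triisopropylsilyl)oxy]indole, via lithium trimethylsilyldiazomethanide 18 (not isolated), via bis-diazoalkene dilithium salt 19 (not isolated), via bis-alkylidene-carbene dilithium salt 20 (not isolated), via 2,2'-dilithio bis-indole 21 (not isolated)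
Conditions: 17 (6 equiv), LiN(i-Pr)2 (6 equiv), THF, −78 °C; then 16, −78 °C → rt; sat. aq NH4Cl
Reagents that add atoms: none
Why: Anion 18 first removes both sulfonamide protons and then adds to each ketone; on warming the lithium α-silyl alkoxide loses lithium trimethylsilanolate in a Peterson-type elimination to give the diazoalkene (19), which extrudes nitrogen to the alkylidene carbene (20). The carbene carbon, whose vacant p orbital lies in the plane of the alkene, is attacked by the ortho sulfonamide nitrogen anion, forming N1–C2 while the former ketone carbon becomes C3 and the alkene becomes C2=C3; the C2–lithium species (21) is protonated on work-up. The closest known reaction type is the Colvin-type generation of alkylidene carbenes from ketones with lithium trimethylsilyldiazomethanide and their capture by an ortho N-sulfonyl nitrogen, an established route from N-tosyl-2-aminoaryl ketones to 3-substituted N-tosylindoles, here run at two sites in one flask. Each pyrrole ring closes by bond formation between nitrogen and the carbene carbon four atoms away, a five-membered closure that is formally 5-endo but needs no distortion because the acceptor orbital points at the nitrogen. No stereocentre is formed. Three selectivities are needed: addition to a ketone flanked by two methoxy groups (secured by the small, strongly nucleophilic 18 in excess and by warming); capture by nitrogen faster than the 1,2-aryl shift that would give a diarylalkyne (secured by the anionic nitrogen held ortho and in plane); and nitrogen, not a flanking methoxy oxygen, as the internal nucleophile (the anion is the far better donor, and an oxonium ylide of a methyl ether has no easy onward path and can revert). The aryl silyl ether, the prenyl alkene (remote from both carbenes) and the methyl ethers are inert to the base at −78 °C.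

Step 12
Reactants: 22 3-{4-[6-(3-methylbut-2-en-1-yl)-1-tosylindol-3-yl]-2,3,5,6-tetramethoxyphenyl}-1-tosyl-5-[(triisopropylsilyl)oxy]indole
Product: 23 3-{4-[6-(3-methylbut-2-en-1-yl)-1H-indol-3-yl]-2,3,5,6-tetramethoxyphenyl}-5-[(triisopropylsilyl)oxy]-1H-indole
Conditions: Mg turnings (excess), MeOH/THF, ultrasound, rt
Reagents that add atoms: none
Why: Electron-transfer desulfonylation of N-sulfonylindoles by magnesium in methanol cleaves both N–S bonds (the indolide is a good leaving group) and should spare the isolated alkene, the methyl ethers and the hindered aryl silyl ether; any material that loses the silyl group early converges on the target in step 13.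

Step 13
Reactants: 23 3-{4-[6-(3-methylbut-2-en-1-yl)-1H-indol-3-yl]-2,3,5,6-tetramethoxyphenyl}-5-[(triisopropylsilyl)oxy]-1H-indole
Product: 24 3-{4-[6-(3-methylbut-2-en-1-yl)-1H-indol-3-yl]-2,3,5,6-tetramethoxyphenyl}-1H-indol-5-ol (target)
Conditions: Bu4NF, AcOH (1:1), THF, 0 °C → rt, under argon
Reagents that add atoms: none
Why: Fluoride-induced cleavage of the aryl O–Si bond; buffering with acetic acid keeps the 5-hydroxyindole protonated and exclusion of air limits its oxidation, while nothing else in the molecule responds to fluoride.

## Compound list

1 | 5-hydroxy-2-nitrobenzaldehyde | O=Cc1cc(O)ccc1[N+](=O)[O-] | starting material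
2 | 2-nitro-5-[(triisopropylsilyl)oxy]benzaldehyde | O=Cc1cc(O[Si](C(C)C)(C(C)C)C(C)C)ccc1[N+](=O)[O-] | intermediate
3 | 2-amino-5-[(triisopropylsilyl)oxy]benzaldehyde | Nc1ccc(O[Si](C(C)C)(C(C)C)C(C)C)cc1C=O | intermediate
4 | N-{2-formyl-4-[(triisopropylsilyl)oxy]phenyl}-4-methylbenzenesulfonamide | Cc1ccc(cc1)S(=O)(=O)Nc1ccc(O[Si](C(C)C)(C(C)C)C(C)C)cc1C=O | intermediate
5 | 4-bromo-2-nitrobenzaldehyde | O=Cc1ccc(Br)cc1[N+](=O)[O-] | starting material
6 | tributyl(3-methylbut-2-en-1-yl)stannane | CCCC[Sn](CCCC)(CCCC)CC=C(C)C | starting material
7 | 4-(3-methylbut-2-en-1-yl)-2-nitrobenzaldehyde | O=Cc1ccc(CC=C(C)C)cc1[N+](=O)[O-] | intermediate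
8 | 2-amino-4-(3-methylbut-2-en-1-yl)benzaldehyde | Nc1cc(CC=C(C)C)ccc1C=O | intermediate
9 | N-[2-formyl-5-(3-methylbut-2-en-1-yl)phenyl]-4-methylbenzenesulfonamide | Cc1ccc(cc1)S(=O)(=O)Nc1cc(CC=C(C)C)ccc1C=O | intermediate
10 | 1,2,4,5-tetramethoxybenzene | COc1cc(OC)c(OC)cc1OC | starting material
11 | 1,4-dibromo-2,3,5,6-tetramethoxybenzene | COc1c(OC)c(Br)c(OC)c(OC)c1Br | intermediate
12 | (4-bromo-2,3,5,6-tetramethoxyphenyl)lithium (not isolated) | [Li]c1c(OC)c(OC)c(Br)c(OC)c1OC | intermediate
13 | N-{2-[(4-bromo-2,3,5,6-tetramethoxyphenyl)(hydroxy)methyl]-4-[(triisopropylsilyl)oxy]phenyl}-4-methylbenzenesulfonamide (racemic) | COc1c(OC)c(C(O)c2cc(O[Si](C(C)C)(C(C)C)C(C)C)ccc2NS(=O)(=O)c2ccc(C)cc2)c(OC)c(OC)c1Br | intermediate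
14 | aryllithium from 13 as its disodium alkoxide/sulfonamide salt (not isolated) | [Li]c1c(OC)c(OC)c(C([O-])c2cc(O[Si](C(C)C)(C(C)C)C(C)C)ccc2[N-]S(=O)(=O)c2ccc(C)cc2)c(OC)c1OC.[Na+].[Na+] | intermediate
15 | 1-{hydroxy[2-(tosylamino)-5-(triisopropylsilyloxy)phenyl]methyl}-4-{hydroxy[2-(tosylamino)-4-(3-methylbut-2-en-1-yl)phenyl]methyl}-2,3,5,6-tetramethoxybenzene (mixture of diastereomers) | COc1c(OC)c(C(O)c2cc(O[Si](C(C)C)(C(C)C)C(C)C)ccc2NS(=O)(=O)c2ccc(C)cc2)c(OC)c(OC)c1C(O)c1ccc(CC=C(C)C)cc1NS(=O)(=O)c1ccc(C)cc1 | intermediate
16 | 1-[2-(tosylamino)-5-(triisopropylsilyloxy)benzoyl]-4-[2-(tosylamino)-4-(3-methylbut-2-en-1-yl)benzoyl]-2,3,5,6-tetramethoxybenzene | COc1c(OC)c(C(=O)c2cc(O[Si](C(C)C)(C(C)C)C(C)C)ccc2NS(=O)(=O)c2ccc(C)cc2)c(OC)c(OC)c1C(=O)c1ccc(CC=C(C)C)cc1NS(=O)(=O)c1ccc(C)cc1 | intermediate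
17 | (trimethylsilyl)diazomethane | C[Si](C)(C)C=[N+]=[N-] | starting material
18 | lithium trimethylsilyldiazomethanide (not isolated) | C[Si](C)(C)C([Li])=[N+]=[N-] | intermediate
19 | bis(diazoalkene) from 16, N,N'-dilithium salt (not isolated) | COc1c(OC)c(C(=C=[N+]=[N-])c2cc(O[Si](C(C)C)(C(C)C)C(C)C)ccc2[N-]S(=O)(=O)c2ccc(C)cc2)c(OC)c(OC)c1C(=C=[N+]=[N-])c1ccc(CC=C(C)C)cc1[N-]S(=O)(=O)c1ccc(C)cc1.[Li+].[Li+] | intermediate
20 | bis(alkylidene carbene) from 19, N,N'-dilithium salt (not isolated) | COc1c(OC)c(C(=[C])c2cc(O[Si](C(C)C)(C(C)C)C(C)C)ccc2[N-]S(=O)(=O)c2ccc(C)cc2)c(OC)c(OC)c1C(=[C])c1ccc(CC=C(C)C)cc1[N-]S(=O)(=O)c1ccc(C)cc1.[Li+].[Li+] | intermediate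
21 | 2,2'-dilithio derivative of 22 (not isolated) | COc1c(OC)c(-c2c([Li])n(S(=O)(=O)c3ccc(C)cc3)c3ccc(O[Si](C(C)C)(C(C)C)C(C)C)cc23)c(OC)c(OC)c1-c1c([Li])n(S(=O)(=O)c2ccc(C)cc2)c2cc(CC=C(C)C)ccc12 | intermediate
22 | 3-{4-[6-(3-methylbut-2-en-1-yl)-1-tosylindol-3-yl]-2,3,5,6-tetramethoxyphenyl}-1-tosyl-5-[(triisopropylsilyl)oxy]indole | COc1c(OC)c(-c2cn(S(=O)(=O)c3ccc(C)cc3)c3ccc(O[Si](C(C)C)(C(C)C)C(C)C)cc23)c(OC)c(OC)c1-c1cn(S(=O)(=O)c2ccc(C)cc2)c2cc(CC=C(C)C)ccc12 | intermediate
23 | 3-{4-[6-(3-methylbut-2-en-1-yl)-1H-indol-3-yl]-2,3,5,6-tetramethoxyphenyl}-5-[(triisopropylsilyl)oxy]-1H-indole | COc1c(OC)c(-c2c[nH]c3ccc(O[Si](C(C)C)(C(C)C)C(C)C)cc23)c(OC)c(OC)c1-c1c[nH]c2cc(CC=C(C)C)ccc12 | intermediate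
24 | 3-{4-[6-(3-methylbut-2-en-1-yl)-1H-indol-3-yl]-2,3,5,6-tetramethoxyphenyl}-1H-indol-5-ol | COc1c(OC)c(-c2c[nH]c3ccc(O)cc23)c(OC)c(OC)c1-c1c[nH]c2cc(CC=C(C)C)ccc12 | target

## Step count and risk

Total step count: 13 (steps 1–3 for aldehyde 4, steps 4–6 for aldehyde 9, step 7 for the central ring, steps 8–13 for assembly, key step and unmasking).
Longest linear sequence: 9 steps (1, 2, 3, 8, 9, 10, 11, 12, 13).

Least certain steps:

**Step 11 (key step).** The most likely failure is that 18 does not add to carbonyl groups that are flanked by two methoxy groups and deactivated by the neighbouring sulfonamide anion, so that 16 is returned. The second is that the carbene rearranges by 1,2-aryl migration to a diarylalkyne, or engages a flanking methoxy oxygen, before nitrogen reaches it. Fallback: set out from 16 and deliver the same carbon as a masked aldehyde instead of a carbene. Wittig reaction of 16 with methoxymethylenetriphenylphosphorane (from (methoxymethyl)triphenylphosphonium chloride and KN(SiMe3)2, in excess, THF) should give the bis(methyl enol ether) F1. Pyridinium p-toluenesulfonate in warm toluene would then protonate each enol ether; the sulfonamide nitrogen adds to the oxocarbenium ion and methanol is lost. This returns to the route at 22.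

**Step 4.** The likely failures are C–C bond formation at the tertiary allyl terminus (branched isomer), migration of the double bond into conjugation with the ring by a palladium hydride, and slow addition of the allyl metal to the activated aldehyde at 90 °C. Fallback: set out from 5 and reverse the polarity of the coupling. Miyaura borylation (bis(pinacolato)diboron, PdCl2(dppf), KOAc, dioxane, 80 °C) should give 2-nitro-4-(4,4,5,5-tetramethyl-1,3,2-dioxaborolan-2-yl)benzaldehyde F2. Allylation of F2 with 1-bromo-3-methylbut-2-ene (Pd(PPh3)4, K2CO3, toluene/water) transfers the aryl group to the unsubstituted terminus of an η3-prenylpalladium intermediate, and no nucleophilic allyl metal is present. This returns to the route at 7.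

**Step 9.** The likely failures are incomplete exchange or proton quench within the poorly soluble polyanion, and sluggish addition of this hindered aryllithium to an aldehyde deactivated by its own sulfonamide anion; both would show up as loss of bromine without C–C bond formation. Fallback: set out from 13 and mask both acidic sites before the exchange. NaH followed by Me3SiCl in THF should give the O,N-bis(trimethylsilyl) derivative F3 in the flask. t-BuLi at −78 °C converts it into the neutral, soluble aryllithium F4, which is added to the sodium salt of 9 to give the silylated adduct F5. K2CO3 in methanol at 0 °C removes both trimethylsilyl groups and returns to the route at 15.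

**Step 12.** The likely failures are incomplete cleavage of one of the two sulfonyl groups and partial loss of the silyl ether in basic methanol, which would expose the hydroxyindole to oxidation and give mixtures. Fallback: set out from 22 and remove all three groups by nucleophilic instead of reductive cleavage. Excess Bu4NF in THF at reflux attacks silicon at once and then the sulfonyl sulfur of both N-sulfonylindoles, giving 24 directly; no new compound is made.

## Further compounds

F1 | step 11 | 1-[2-methoxy-1-(2-tosylamino-5-triisopropylsilyloxyphenyl)vinyl]-4-[2-methoxy-1-(2-tosylamino-4-prenylphenyl)vinyl]-2,3,5,6-tetramethoxybenzene (mixture of alkene isomers) | COc1c(OC)c(C(=COC)c2cc(O[Si](C(C)C)(C(C)C)C(C)C)ccc2NS(=O)(=O)c2ccc(C)cc2)c(OC)c(OC)c1C(=COC)c1ccc(CC=C(C)C)cc1NS(=O)(=O)c1ccc(C)cc1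
F2 | step 4 | 2-nitro-4-(4,4,5,5-tetramethyl-1,3,2-dioxaborolan-2-yl)benzaldehyde | O=Cc1ccc(B2OC(C)(C)C(C)(C)O2)cc1[N+](=O)[O-]
F3 | step 9 | O,N-bis(trimethylsilyl) derivative of 13 (racemic) | COc1c(OC)c(C(O[Si](C)(C)C)c2cc(O[Si](C(C)C)(C(C)C)C(C)C)ccc2N([Si](C)(C)C)S(=O)(=O)c2ccc(C)cc2)c(OC)c(OC)c1Br
F4 | step 9 | aryllithium from F3 | [Li]c1c(OC)c(OC)c(C(O[Si](C)(C)C)c2cc(O[Si](C(C)C)(C(C)C)C(C)C)ccc2N([Si](C)(C)C)S(=O)(=O)c2ccc(C)cc2)c(OC)c1OC
F5 | step 9 | O,N-bis(trimethylsilyl) derivative of 15, silyl groups on the silyloxyphenyl arm (mixture of diastereomers) | COc1c(OC)c(C(O[Si](C)(C)C)c2cc(O[Si](C(C)C)(C(C)C)C(C)C)ccc2N([Si](C)(C)C)S(=O)(=O)c2ccc(C)cc2)c(OC)c(OC)c1C(O)c1ccc(CC=C(C)C)cc1NS(=O)(=O)c1ccc(C)cc1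
F0 | step 12 | none | none
A1 | alternative 1 | N-Boc (hydroxyindole), N-triisopropylsilyl (prenylindole) derivative of the target | COc1c(OC)c(-c2cn(C(=O)OC(C)(C)C)c3ccc(O)cc23)c(OC)c(OC)c1-c1cn([Si](C(C)C)(C(C)C)C(C)C)c2cc(CC=C(C)C)ccc12
A2 | alternative 1 | tert-butyl (furan-2-yl){2-hydroxy-2-[2,3,5,6-tetramethoxy-4-(6-prenyl-1-triisopropylsilylindol-3-yl)phenyl]but-3-yn-1-yl}carbamate (racemic) | C#CC(O)(CN(C(=O)OC(C)(C)C)c1ccco1)c1c(OC)c(OC)c(-c2cn([Si](C(C)C)(C(C)C)C(C)C)c3cc(CC=C(C)C)ccc23)c(OC)c1OC
A3 | alternative 2 | 2,2'-bis(trimethylsilyl) O-triisopropylsilyl derivative of the target | COc1c(OC)c(-c2c([Si](C)(C)C)[nH]c3cc(CC=C(C)C)ccc23)c(OC)c(OC)c1-c1c([Si](C)(C)C)[nH]c2ccc(O[Si](C(C)C)(C(C)C)C(C)C)cc12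
A4 | alternative 2 | 2-bromo-5-(3-methylbut-2-en-1-yl)aniline | Nc1cc(CC=C(C)C)ccc1Br
A5 | alternative 2 | 3-{2,3,5,6-tetramethoxy-4-[(trimethylsilyl)ethynyl]phenyl}-2-(trimethylsilyl)-5-[(triisopropylsilyl)oxy]-1H-indole | C[Si](C)(C)C#Cc1c(OC)c(OC)c(-c2c([Si](C)(C)C)[nH]c3ccc(O[Si](C(C)C)(C(C)C)C(C)C)cc23)c(OC)c1OC
A6 | alternative 3 | N,N'-di-Boc O-triisopropylsilyl 6-chloroindole analogue of the target | COc1c(OC)c(-c2cn(C(=O)OC(C)(C)C)c3ccc(O[Si](C(C)C)(C(C)C)C(C)C)cc23)c(OC)c(OC)c1-c1cn(C(=O)OC(C)(C)C)c2cc(Cl)ccc12
A7 | alternative 3 | tert-butyl carbamate | CC(C)(C)OC(N)=O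
A8 | alternative 3 | 1-[2-bromo-1-(2-bromo-5-triisopropylsilyloxyphenyl)vinyl]-4-[2-bromo-1-(2-bromo-4-chlorophenyl)vinyl]-2,3,5,6-tetramethoxybenzene (alkene geometry unspecified) | COc1c(OC)c(C(=CBr)c2cc(O[Si](C(C)C)(C(C)C)C(C)C)ccc2Br)c(OC)c(OC)c1C(=CBr)c1ccc(Cl)cc1Br
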